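**Retrosynthetic overview**
- Target ⇐ fluoride desilylation and O-methylation of a 7-hydroxy-2,2-dimethylchromen-6-yl ketone that already carries the (S)-α-silyloxy side chain.
- Key disconnection: both chromene rings in one pot. The benzene ring comes from a [4+2] of a terminal ynone (C5–C6 plus side chain) with a 1-methoxy-1,3-bis(silyloxy)diene (C7–C8–C8a–C4a). The pyran ring comes from the diene's side-chain carbinol via o-quinone methide and oxa-6π closure.
- Ynone ⇐ Weinreb amide ⇐ (S)-4-hydroxyphenyllactic acid ⇐ L-tyrosine; the only stereocentre comes from the chiral pool.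
- Diene ⇐ δ-hydroxy-β-keto ester ⇐ methyl acetoacetate dianion + prenal.
- Ring order: the 4-hydroxyphenyl ring is bought; the chromene benzene ring and then its pyran ring form in the key step.

Assumption: a one-pot operation counts as one step. The carbinol centre of the diene building block is left racemic because the key step destroys it.

**Route**

Step 1
Reactants: 1 L-tyrosine
Product: 2 (S)-2-hydroxy-3-(4-hydroxyphenyl)propanoic acid
Conditions: NaNO2, 1 M H2SO4 (aq), 0 °C → rt
Reagents that add atoms: water (O)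
Why: Diazotisation of the α-amino acid (deaminative hydroxylation) runs by double inversion through carboxylate participation, so the L-(S) configuration is retained.

Step 2
Reactants: 2 (S)-2-hydroxy-3-(4-hydroxyphenyl)propanoic acid
Product: 3 (S)-2-hydroxy-3-(4-hydroxyphenyl)-N-methoxy-N-methylpropanamide
Conditions: MeNHOMe·HCl, EDC·HCl, HOBt, NMM, DMF, 0 °C → rt
Reagents that add atoms: N,O-dimethylhydroxylamine hydrochloride (CNOC.Cl)
Why: Carbodiimide/HOBt amide coupling gives the Weinreb amide; the amine outcompetes the free hydroxyls and the stereocentre is not touched.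

Step 3
Reactants: 3 (S)-2-hydroxy-3-(4-hydroxyphenyl)-N-methoxy-N-methylpropanamide
Product: 4 (S)-2-[(tert-butyldimethylsilyl)oxy]-3-{4-[(tert-butyldimethylsilyl)oxy]phenyl}-N-methoxy-N-methylpropanamide
Conditions: TBSCl, imidazole, DMF, rt
Reagents that add atoms: tert-butyldimethylsilyl chloride (CC(C)(C)[Si](C)(C)Cl)
Why: Imidazole-promoted silylation caps the phenol and the secondary alcohol as TBS ethers, which survive the Grignard, thermal and mildly acidic steps and fall to fluoride at the end.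

Step 4
Reactants: 4 (S)-2-[(tert-butyldimethylsilyl)oxy]-3-{4-[(tert-butyldimethylsilyl)oxy]phenyl}-N-methoxy-N-methylpropanamide
Product: 5 (S)-4-[(tert-butyldimethylsilyl)oxy]-5-{4-[(tert-butyldimethylsilyl)oxy]phenyl}pent-1-yn-3-one
Conditions: HC≡CMgBr (3 equiv), THF, −20 → 0 °C; inverse quench into cold 1 M HCl/Et2O
Reagents that add atoms: ethynylmagnesium bromide (C#C[Mg]Br)
Why: Weinreb ketone synthesis: the chelated tetrahedral adduct stops at single addition and the inverse acidic quench keeps freed MeNHOMe from adding to the ynone; the weakly basic acetylide does not enolise the α-silyloxy centre.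

Step 5
Reactants: 6 methyl acetoacetate; 7 3-methylbut-2-enal (prenal)
Product: 9 methyl 5-hydroxy-7-methyl-3-oxooct-6-enoate (racemic), via acetoacetate dianion 8 (not isolated)
Conditions: NaH, THF, 0 °C; n-BuLi, 0 °C; then 7, −78 °C; AcOH quench
Reagents that add atoms: none
Why: Weiler dianion aldol: the γ-carbon of the dianion adds 1,2 to the enal; the new carbinol centre is racemic on purpose because step 7 erases it.

Step 6
Reactants: 9 methyl 5-hydroxy-7-methyl-3-oxooct-6-enoate
Product: 10 1-methoxy-7-methyl-1,3,5-tris(trimethylsilyloxy)octa-1,3,6-triene (racemic; enol-ether E/Z mixture; used crude)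
Conditions: TMSOTf (3.3 equiv), Et3N (4.5 equiv), Et2O, 0 °C → rt
Reagents that add atoms: trimethylsilyl triflate (C[Si](C)(C)OS(=O)(=O)C(F)(F)F)
Why: Soft enolisation with silyl triflate/amine silylates the alcohol and turns the β-keto ester into the Chan-type 1-methoxy-1,3-bis(silyloxy)diene in one pot.

Step 7
Reactants: 5 (S)-4-[(tert-butyldimethylsilyl)oxy]-5-{4-[(tert-butyldimethylsilyl)oxy]phenyl}pent-1-yn-3-one; 10 1-methoxy-7-methyl-1,3,5-tris(trimethylsilyloxy)octa-1,3,6-triene (1.5 equiv)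
Product: 14 (2S)-2-[(tert-butyldimethylsilyl)oxy]-3-{4-[(tert-butyldimethylsilyl)oxy]phenyl}-1-(7-hydroxy-2,2-dimethyl-2H-chromen-6-yl)propan-1-one, via Diels–Alder adduct 11 (not isolated), via resorcinol allylic alcohol 12 (not isolated), via o-quinone methide 13 (not isolated)
Conditions: PhMe, 60 °C; then PPTS (0.2 equiv), MeOH (10 equiv), 60 °C, one pot
Reagents that add atoms: none
Why: Proposed new method: the electron-rich diene adds to the terminal ynone in a siloxydiene [4+2] benzannulation, its nucleophilic terminus C4 bonding to the ynone β-carbon, which places the acyl group next to the ester-derived oxygen and the side chain next to the ketone-derived oxygen; PPTS/MeOH then removes the TMS groups and aromatises the adduct, the benzylic and dimethylallylic carbinol ortho to the new phenol loses water to the o-quinone methide, and this closes by oxa-6π electrocyclisation to the 2,2-dimethyl-2H-chromene; the closest known reaction types are Danishefsky/Chan-diene–alkynone benzannulations and the benzannulation/o-quinone methide/electrocyclisation cascade that gives chromenes from Fischer carbenes and alkenyl propargyl ethers; the (S)-centre is a spectator and the racemic centre of 10 is destroyed.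

Step 8
Reactants: 14 (2S)-2-[(tert-butyldimethylsilyl)oxy]-3-{4-[(tert-butyldimethylsilyl)oxy]phenyl}-1-(7-hydroxy-2,2-dimethyl-2H-chromen-6-yl)propan-1-one
Product: 15 (2S)-2-[(tert-butyldimethylsilyl)oxy]-3-{4-[(tert-butyldimethylsilyl)oxy]phenyl}-1-(7-methoxy-2,2-dimethyl-2H-chromen-6-yl)propan-1-one
Conditions: MeI, K2CO3, acetone, 40 °C
Reagents that add atoms: iodomethane (CI)
Why: Williamson O-methylation of the only free (chelated) phenol; the weak heterogeneous base in dry acetone should neither cleave the aryl silyl ether nor enolise the α-silyloxy ketone.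

Step 9
Reactants: 15 (2S)-2-[(tert-butyldimethylsilyl)oxy]-3-{4-[(tert-butyldimethylsilyl)oxy]phenyl}-1-(7-methoxy-2,2-dimethyl-2H-chromen-6-yl)propan-1-one
Product: 16 Lespeflorin C7, (2S)-2-hydroxy-3-(4-hydroxyphenyl)-1-(7-methoxy-2,2-dimethyl-2H-chromen-6-yl)propan-1-one
Conditions: TBAF, AcOH (1:1), THF, 0 °C → rt
Reagents that add atoms: none
Why: Fluoride desilylation buffered with AcOH removes both TBS groups without base-induced epimerisation or α-ketol rearrangement and leaves the chromene intact.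

**Compound list**

1 | L-tyrosine, (S)-2-amino-3-(4-hydroxyphenyl)propanoic acid | N[C@@H](Cc1ccc(O)cc1)C(=O)O | starting material
2 | (S)-2-hydroxy-3-(4-hydroxyphenyl)propanoic acid | O[C@@H](Cc1ccc(O)cc1)C(=O)O | intermediate
3 | (S)-2-hydroxy-3-(4-hydroxyphenyl)-N-methoxy-N-methylpropanamide | CON(C)C(=O)[C@@H](O)Cc1ccc(O)cc1 | intermediate
4 | (S)-2-[(tert-butyldimethylsilyl)oxy]-3-{4-[(tert-butyldimethylsilyl)oxy]phenyl}-N-methoxy-N-methylpropanamide | CON(C)C(=O)[C@@H](O[Si](C)(C)C(C)(C)C)Cc1ccc(O[Si](C)(C)C(C)(C)C)cc1 | intermediate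
5 | (S)-4-[(tert-butyldimethylsilyl)oxy]-5-{4-[(tert-butyldimethylsilyl)oxy]phenyl}pent-1-yn-3-one | C#CC(=O)[C@@H](O[Si](C)(C)C(C)(C)C)Cc1ccc(O[Si](C)(C)C(C)(C)C)cc1 | intermediate
6 | methyl acetoacetate | COC(=O)CC(C)=O | starting material
7 | 3-methylbut-2-enal (prenal) | CC(C)=CC=O | starting material
8 | sodium lithium dianion of methyl acetoacetate (not isolated) | [Na+].[Li+].COC(=O)[CH-]C(=O)[CH2-] | intermediate
9 | methyl 5-hydroxy-7-methyl-3-oxooct-6-enoate (racemic) | COC(=O)CC(=O)CC(O)C=C(C)C | intermediate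
10 | 1-methoxy-7-methyl-1,3,5-tris(trimethylsilyloxy)octa-1,3,6-triene (racemic, E/Z mixture) | COC(O[Si](C)(C)C)=CC(O[Si](C)(C)C)=CC(O[Si](C)(C)C)C=C(C)C | intermediate
11 | Diels–Alder adduct (not isolated): (2S)-2-(TBSO)-3-[4-(TBSO)phenyl]-1-{6-methoxy-3-[3-methyl-1-(trimethylsilyloxy)but-2-enyl]-4,6-bis(trimethylsilyloxy)cyclohexa-1,4-dien-1-yl}propan-1-one, diastereomer mixture | COC1(O[Si](C)(C)C)C=C(O[Si](C)(C)C)C(C(O[Si](C)(C)C)C=C(C)C)C=C1C(=O)[C@@H](O[Si](C)(C)C(C)(C)C)Cc1ccc(O[Si](C)(C)C(C)(C)C)cc1 | intermediate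
12 | resorcinol allylic alcohol (not isolated): (2S)-2-(TBSO)-3-[4-(TBSO)phenyl]-1-[2,4-dihydroxy-5-(1-hydroxy-3-methylbut-2-enyl)phenyl]propan-1-one | CC(C)=CC(O)c1cc(C(=O)[C@@H](O[Si](C)(C)C(C)(C)C)Cc2ccc(O[Si](C)(C)C(C)(C)C)cc2)c(O)cc1O | intermediate
13 | o-quinone methide (not isolated): (2S)-2-(TBSO)-3-[4-(TBSO)phenyl]-1-[6-hydroxy-3-(3-methylbut-2-enylidene)-4-oxocyclohexa-1,5-dien-1-yl]propan-1-one | CC(C)=CC=C1C=C(C(=O)[C@@H](O[Si](C)(C)C(C)(C)C)Cc2ccc(O[Si](C)(C)C(C)(C)C)cc2)C(O)=CC1=O | intermediate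
14 | (2S)-2-[(tert-butyldimethylsilyl)oxy]-3-{4-[(tert-butyldimethylsilyl)oxy]phenyl}-1-(7-hydroxy-2,2-dimethyl-2H-chromen-6-yl)propan-1-one | CC1(C)C=Cc2cc(C(=O)[C@@H](O[Si](C)(C)C(C)(C)C)Cc3ccc(O[Si](C)(C)C(C)(C)C)cc3)c(O)cc2O1 | intermediate
15 | (2S)-2-[(tert-butyldimethylsilyl)oxy]-3-{4-[(tert-butyldimethylsilyl)oxy]phenyl}-1-(7-methoxy-2,2-dimethyl-2H-chromen-6-yl)propan-1-one | COc1cc2c(cc1C(=O)[C@@H](O[Si](C)(C)C(C)(C)C)Cc1ccc(O[Si](C)(C)C(C)(C)C)cc1)C=CC(C)(C)O2 | intermediate
16 | Lespeflorin C7, (2S)-2-hydroxy-3-(4-hydroxyphenyl)-1-(7-methoxy-2,2-dimethyl-2H-chromen-6-yl)propan-1-one | COc1cc2c(cc1C(=O)[C@@H](O)Cc1ccc(O)cc1)C=CC(C)(C)O2 | target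

**Step count**

Total steps: 9. Longest linear sequence: 7 (steps 1, 2, 3, 4, 7, 8, 9).

**Steps most likely to fail, with fallbacks**

Step 7 (key cascade). The 4-substituted diene is an E/Z mixture and only one isomer reaches the s-cis geometry for a concerted [4+2]. The acid stage must also ionise the benzylic carbinol without cleaving the secondary TBS ether. Fallback: give up the de novo arene construction and acylate a preformed chromene. Bought 4-bromo-3-methoxyphenol (COc1cc(O)ccc1Br) is condensed with prenal 7 (PhB(OH)2, AcOH, PhMe, reflux) to 6-bromo-7-methoxy-2,2-dimethyl-2H-chromene F1. Br/Li exchange (t-BuLi, THF, −78 °C) gives (7-methoxy-2,2-dimethyl-2H-chromen-6-yl)lithium F2, which is added to Weinreb amide 4. This sets out from 4 and comes back to the route at 15, so steps 4–8 are not needed.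

Step 6 (tris-silyl diene). The γ-substituted keto ester may enolise sluggishly or C-silylate, and the allylic silyloxy group may eliminate. Fallback: take the oxygen out of the side chain and restore the oxidation level after ring formation. Dianion 8 is alkylated with prenyl bromide (CC(C)=CCBr) to methyl 7-methyl-3-oxooct-6-enoate F3. Two-stage hard enolisation (TMSCl/Et3N to methyl 7-methyl-3-(trimethylsilyloxy)octa-2,6-dienoate F4, then LDA/TMSCl, THF, −78 °C) gives 1-methoxy-7-methyl-1,3-bis(trimethylsilyloxy)octa-1,3,6-triene F5. This reacts with ynone 5 (PhMe, 60 °C; then PPTS, MeOH) through the prenyl cycloadduct F6 to the 5-prenyl-2,4-dihydroxyphenyl ketone F7. DDQ (PhH, rt → 60 °C) abstracts the benzylic hydride to o-quinone methide 13, which closes to 14. This sets out from 8 and 5 and comes back at 14.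

Step 8 (O-methylation). The chelated phenol may react slowly, carbonate may nick the aryl silyl ether (then the wrong phenol is methylated), and the α-centre may epimerise. Fallback: bring the methyl ether in with the diene so no methylation is needed. Bought 1,1-dimethoxyethene (COC(=C)OC) is acylated with AcCl/Et3N to 4,4-dimethoxybut-3-en-2-one F8. LDA, then prenal 7, then TMSCl gives 1,1-dimethoxy-7-methyl-5-(trimethylsilyloxy)octa-1,6-dien-3-one F9, and LDA/TMSCl gives 1,1-dimethoxy-7-methyl-3,5-bis(trimethylsilyloxy)octa-1,3,6-triene F10. With ynone 5 under the step-7 conditions the dimethoxy cycloadduct F11 aromatises by loss of methanol, keeping one methoxy at C7, to the methoxy phenol allylic alcohol F12. This dehydrates to the methoxy o-quinone methide F13, which closes to 15. This sets out from 7 and 5 and comes back at 15.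

**Further compounds**

F1 | step 7 | 6-bromo-7-methoxy-2,2-dimethyl-2H-chromene | COc1cc2c(cc1Br)C=CC(C)(C)O2
F2 | step 7 | (7-methoxy-2,2-dimethyl-2H-chromen-6-yl)lithium | COc1cc2c(cc1[Li])C=CC(C)(C)O2
F3 | step 6 | methyl 7-methyl-3-oxooct-6-enoate | COC(=O)CC(=O)CCC=C(C)C
F4 | step 6 | methyl 7-methyl-3-(trimethylsilyloxy)octa-2,6-dienoate (E/Z mixture) | COC(=O)C=C(CCC=C(C)C)O[Si](C)(C)C
F5 | step 6 | 1-methoxy-7-methyl-1,3-bis(trimethylsilyloxy)octa-1,3,6-triene (E/Z mixture) | COC(O[Si](C)(C)C)=CC(O[Si](C)(C)C)=CCC=C(C)C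
F6 | step 6 | prenyl cycloadduct: (2S)-2-(TBSO)-3-[4-(TBSO)phenyl]-1-[6-methoxy-3-(3-methylbut-2-enyl)-4,6-bis(trimethylsilyloxy)cyclohexa-1,4-dien-1-yl]propan-1-one | COC1(O[Si](C)(C)C)C=C(O[Si](C)(C)C)C(CC=C(C)C)C=C1C(=O)[C@@H](O[Si](C)(C)C(C)(C)C)Cc1ccc(O[Si](C)(C)C(C)(C)C)cc1
F7 | step 6 | (2S)-2-(TBSO)-3-[4-(TBSO)phenyl]-1-[2,4-dihydroxy-5-(3-methylbut-2-enyl)phenyl]propan-1-one | CC(C)=CCc1cc(C(=O)[C@@H](O[Si](C)(C)C(C)(C)C)Cc2ccc(O[Si](C)(C)C(C)(C)C)cc2)c(O)cc1O
F8 | step 8 | 4,4-dimethoxybut-3-en-2-one | COC(OC)=CC(C)=O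
F9 | step 8 | 1,1-dimethoxy-7-methyl-5-(trimethylsilyloxy)octa-1,6-dien-3-one (racemic) | COC(OC)=CC(=O)CC(O[Si](C)(C)C)C=C(C)C
F10 | step 8 | 1,1-dimethoxy-7-methyl-3,5-bis(trimethylsilyloxy)octa-1,3,6-triene (racemic, E/Z mixture) | COC(OC)=CC(O[Si](C)(C)C)=CC(O[Si](C)(C)C)C=C(C)C
F11 | step 8 | dimethoxy cycloadduct: (2S)-2-(TBSO)-3-[4-(TBSO)phenyl]-1-{6,6-dimethoxy-3-[3-methyl-1-(trimethylsilyloxy)but-2-enyl]-4-(trimethylsilyloxy)cyclohexa-1,4-dien-1-yl}propan-1-one | COC1(OC)C=C(O[Si](C)(C)C)C(C(O[Si](C)(C)C)C=C(C)C)C=C1C(=O)[C@@H](O[Si](C)(C)C(C)(C)C)Cc1ccc(O[Si](C)(C)C(C)(C)C)cc1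
F12 | step 8 | methoxy phenol allylic alcohol: (2S)-2-(TBSO)-3-[4-(TBSO)phenyl]-1-[4-hydroxy-5-(1-hydroxy-3-methylbut-2-enyl)-2-methoxyphenyl]propan-1-one | CC(C)=CC(O)c1cc(C(=O)[C@@H](O[Si](C)(C)C(C)(C)C)Cc2ccc(O[Si](C)(C)C(C)(C)C)cc2)c(OC)cc1O
F13 | step 8 | methoxy o-quinone methide: (2S)-2-(TBSO)-3-[4-(TBSO)phenyl]-1-[6-methoxy-3-(3-methylbut-2-enylidene)-4-oxocyclohexa-1,5-dien-1-yl]propan-1-one | CC(C)=CC=C1C=C(C(=O)[C@@H](O[Si](C)(C)C(C)(C)C)Cc2ccc(O[Si](C)(C)C(C)(C)C)cc2)C(OC)=CC1=O
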